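The product, target with idle complex B counted in, reads nearly the same in Saturday's run and Tuesday's run at 2.50 h: 8.8% against 9.4%, a ratio of 1.07 for a catalyst ratio of 2.23.

| flask | substrate | gas phase | catalyst | remark | time |
|---|---|---|---|---|---|
| Saturday's | 0.85 M | 54 mM (held) | 94 mM | run made earlier |  |
| Tuesday's | 0.85 M | 54 mM (held) | 210 mM | run made earlier |  |
| Thursday's | 1.3 M | 54 mM (held) | 140 mM | run made earlier |  |
| flask | 0.85 M | 54 mM (held) | 140 mM |  | 4.0 h |

| run | time / h | target / % | idle complex B / % |
|---|---|---|---|
| Saturday's | 0.133 | 0 | 0 |
| Saturday's | 0.333 | 0.9 | 0.1 |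
| Saturday's | 0.667 | 2.2 | 0.1 |
| Saturday's | 1.00 | 4.4 | 0.3 |
| Saturday's | 1.33 | 4.9 | 0.3 |
| Saturday's | 2.00 | 7.8 | 0.2 |
| Saturday's | 2.50 | 8.8 | 1.0 |
| Tuesday's | 0.200 | 1.3 | 0.1 |
| Tuesday's | 0.333 | 1.5 | 0.2 |
| Tuesday's | 0.417 | 1.9 | 0.4 |
| Tuesday's | 0.667 | 2.6 | 0.2 |
| Tuesday's | 1.00 | 4.2 | 0.3 |
| Tuesday's | 1.50 | 6.1 | 0.3 |
| Tuesday's | 2.50 | 9.4 | 0.9 |
| Thursday's | 0.200 | 0.5 | 0 |
| Thursday's | 0.667 | 2.0 | 0.1 |
| Thursday's | 1.00 | 3.2 | 0 |
| Thursday's | 1.50 | 4.6 | 0 |
| Thursday's | 2.50 | 7.3 | 0.7 |

(each reading ± 0.3 percentage points)

- what is said of target includes idle complex B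
- at the start none of the gas is dissolved
- steps that have been proposed: gas phase <-> dissolved gas; substrate + catalyst <-> idle complex A; catalyst + target <-> idle complex B; substrate + dissolved gas + catalyst <-> catalyst + target

- teal: doubling the transfer coefficient of the gas phase, all else as stated
- green: doubling the saturation concentration of gas phase, all else as stated
- amber: doubling the amount of catalyst, all else as stated

* how much target and idle complex B together there is at 4.0 h, in percent of the substrate charged
* concentration of dissolved gas in solution at 2.0 h, in percent of saturation
* the change that raises the amount of target and idle complex B together at 4.0 h, in percent of the substrate charged most ("none" if none brings more than 2 percentage points) (teal / green / amber / none)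
* amount of target and idle complex B together at 4.0 h, in percent of the substrate charged, after teal

So I take the crossing of the gas as the rate-limiting step and the catalysed step as near balance, since the product ratio stands below the catalyst ratio.

What then happens to the pace? With that step near balance, c(dissolved gas) follows c(target)/c(substrate). Taking c(substrate) as steady, the crossing, proportional to the gap between saturation and c(dissolved gas), slackens in step with the product made. The two runs averaged read 4.30% at 1.00 h and 9.10% at 2.50 h. Pace against product over these two stretches falls with a slope of 0.242 h⁻¹, and the line meets zero at 19.9%. This reading, with its scatter, is the ceiling: the product in balance with a saturated solution.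

How full is the solution in the flask? The percent of saturation equals product over ceiling, which grows as one minus exp(−slope × time). That gives me 38.3% at 2.0 h and a product of 12.4% at 4.0 h.

Which change pays? Teal doubles the slope and keeps the ceiling, giving 17.1%, a gain of 4.7 percentage points. Green doubles the ceiling and keeps the slope, so its gain is 12 points, larger, and I choose green.

The forecast, which says the product “climbs almost linearly”, gives 15.5%, 8%, green and 28%, so its product stands above mine and its saturation below mine.

The flask gives 13.0%, 40.2% and green, with gains of 11 points for green, 4.5 points for teal and 0.42 points for amber, and 17.5% after teal.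

    gas phase ⇌ dissolved gas, rate k1*(csat - [dissolved gas]) (kL = 0.0180 min⁻¹)
    substrate + catalyst ⇌ idle complex A, settled at all times (K = 1.30 L mol⁻¹)
    catalyst + target ⇌ idle complex B (K = 2.80 L mol⁻¹, k = 0.0200 L mol⁻¹ min⁻¹)
    substrate + dissolved gas + catalyst ⇌ catalyst + target (K = 4.70 L mol⁻¹, k = 2.80 L² mol⁻² min⁻¹)

In the flask, the backward turnover of the catalysed step is 84% of the forward one. At 4.00 h the flask's product over the ceiling is 65.3%, and its dissolved gas, 0.0334 M, is 61.9% of saturation. The neighbouring flask is the same charge stopped at 1.0 h, with a product of 4.16%. Over the ceiling that makes 20.9%, and its dissolved gas, 0.0137 M, stands at 25.3% of saturation.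

(All runs stem from a simulated flask from invented constants; scatter was added.)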